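The constants used here stand for no real mixture; what happens was integrated by code.

You have to choose which change to buy for this flask, so first see what stands in it.

E 20 mM; Z 0.950 equiv; time 40 min; volume of the second phase over the first 1.0

    X ⇌ Z, rate k1*([X] - [Z]/K1) per volume of the first phase (K1 = 3.3, k1 = 0.0025 s⁻¹)
    E + X ⇌ E.X (K2 = 560 L mol⁻¹, k2 = 0.18 L mol⁻¹ s⁻¹)
    J ⇌ E.X, rate k3*(cs3 - [E.X]) while solid is left; crystals form when [E.X] > cs3 (cs3 = 0.27 mM, k3 = 0.26 s⁻¹)

- amount of E.X and J together at 40 min, in percent of the E charged
- concentration of E.X in solution at 20 min, in percent of saturation
- the change that raises the amount of E.X and J together at 40 min, in percent of the E charged most ("none" if none brings more than 2 percentage points) (cedar / ash / elm / larch / none)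
- amount of E.X and J together at 40 min, in percent of the E charged, after elm

- cedar: doubling the solubility in step 3, all else as stated
- ash: doubling the transfer coefficient of step 1, all else as stated
- elm: doubling the dissolution coefficient of step 3, all else as stated
- larch: doubling the amount of Z, all else as stated

- what is said of E.X includes J
- in the second phase: Z; everything else is in the first
- charges count per volume of the first phase; a concentration in a rate is the amount of a species over the volume of its own phase; every rate counts per litre of the first phase
- J is a solid; its amount is given per volume of the solution
- run time (flask): 40 min

Z must cross into the first phase as X before E can take it, and y counts E.X and J together, so reckon the loss of Z. A molecule of X lasts 2.73 min, which is shorter than the 40 min run, so take c(X) as steady. The way back of E.X into E and X is left out on other grounds. Once crystals are there, they take up dissolved E.X within 0.0641 min, shorter than that life of X, so take c(E.X) as near its solubility of 0.27 mM. At that level and with E at its charge, the way back balances a c(X) of 0.0241 mM, which is smaller than the steady 2.36 mM at the start. Z then falls with the series constant, a pseudo-first-order constant for the two steps in a row: transfer coefficient over partition ratio and volume ratio, times the share of X that E takes rather than the transfer back. With E at its charge this is 0.0268 min⁻¹.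

Held there for 40 min, Z loses 62.5 % of the E charged, your bound from above. So c(E) stays above 7.50 mM. Held there, the constant gives a loss of 44.8 %. The steady X then holds 1.98 mM, which leaves 34.9 % as the bound from below.

Go round once. The middle of the two losses puts the mean c(E) at 14.6 mM, and the loss becomes 57.6 %. With c(X) then 1.41 mM, I commit to y of 50.6 %, and to the same after elm, since y counts both forms. Doubling the transfer coefficient raises the constant by a factor of 1.42, less than the doubling of Z gives, so I choose larch. I do not reckon sat.

The forecast, inside the bracket, gives 50.5 %, 106 %, larch and 50.5 %, holding that “doubling Z helps most”. The flask gives 50.2 %, 106 %, larch with a gain of 31 percentage points, and 50.2 %.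

Run the same reckoning on the neighbour flask with 80 mM of E, the recipe otherwise held. The series constant at the charge is 0.0387 min⁻¹, so the upper bound is 74.8 %. The lower loss is 62.6 %, and the round through the mean c(E) gives 72.4 %. Taking off c(X) of 2.11 mM leaves 69.8 %. That neighbour flask gives 68.1 %, with 2.15 mM of X in it.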